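The six-membered carbocycle (C1–C6) is disconnected at its only alkene, C2=C3, which lies between the two ketone carbons C1 and C4. Both are carried as allylic carbinols held cis on the preformed C5–C6 oxirane, so one ring-closing metathesis joins the C3 vinyl group to the 1,1-disubstituted C2 alkene, closing the ring and forming the trisubstituted alkene with loss of ethylene. The precursor is an acyclic cis-epoxy diene diol that already has C5, C6 and C7 in their final configuration, both acetates and the complete chain, with C12 free as the electron-poor dienal so that C8=C9 and C10=C11 stay out of the metathesis. One oxidation then gives the ene-dione.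

Key step: step 17

Locants used throughout: ring C1(=O), C2(CH2OAc), C3H, C4(=O), C5 and C6H, with the oxirane on C5–C6; chain C7H(OAc), C8H, C9(Me), C10H, C11H, C12HO.

Remarks on the chemistry:
- Assumption: the C1 and C4 carbinol centres are formed without control and are destroyed in the last step, so they are carried as epimer mixtures and their SMILES leave these centres undefined. The C4 epimers become separable diastereomers after step 10 and may be advanced in parallel if that eases analysis.
- Ring size does not exclude the chain alkenes from the metathesis: the C3 alkylidene could close a five-membered ring (C3, C4, C5, C7, C8) on C8=C9 or a seven-membered ring on C10=C11. The substrate therefore carries the chain as the free dienal (both chain alkenes electron-poor, C9 fully substituted), keeps the C7 oxygen acetylated and leaves the C1 and C4 hydroxyls free.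
- The configuration of the oxirane is assigned from the known facial rule of the titanium tartrate epoxidation; the unnatural D-(−)-tartrate is required.

**Dienyl iodide (C8–C12)**

Step 1
Reactants: 1 prop-2-yn-1-ol
Product: 3 (E)-3-iodo-2-methylprop-2-en-1-ol, via alkenylalane 2 (not isolated)
Conditions: Me3Al (3 equiv), Cp2ZrCl2 (0.25 equiv), CH2Cl2, 0 °C to rt; then I2, THF, −30 to 0 °C
Reagents that add atoms: trimethylaluminium C[Al](C)C; iodine II
Why: Zirconium-catalysed carboalumination (Negishi) adds methyl and aluminium syn across the alkyne with methyl on the internal carbon, and iodinolysis of the alkenyl C–Al bond with retention fixes the E geometry of the later C8=C9 bond.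

Step 2
Reactants: 3 (E)-3-iodo-2-methylprop-2-en-1-ol
Product: 4 (E)-3-iodo-2-methylprop-2-enal
Conditions: MnO2 (activated, 15 equiv), CH2Cl2, rt, dark
Reagents that add atoms: none
Why: Allylic alcohol oxidation with activated MnO2 stops at the enal and leaves the alkenyl iodide and its geometry untouched.

Step 3
Reactants: 4 (E)-3-iodo-2-methylprop-2-enal; 5 tributyl(1,3-dioxolan-2-ylmethyl)phosphonium bromide
Product: 7 2-[(1E,3E)-4-iodo-3-methylbuta-1,3-dien-1-yl]-1,3-dioxolane, via phosphonium ylide 6 (not isolated)
Conditions: 5, t-BuOK, THF, 0 °C; then 4, 0 °C to rt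
Reagents that add atoms: none
Why: Wittig olefination with the preformed trialkylphosphonium ylide, which is known to give mainly E alkenes with enals, adds C11–C12 with the aldehyde already masked as the dioxolane (any Z isomer is removed by chromatography).

**C2 unit**

Step 4
Reactants: 8 2-bromoprop-2-en-1-ol
Product: 9 2-bromoprop-2-en-1-yl acetate
Conditions: Ac2O, pyridine, DMAP (cat.), CH2Cl2, 0 °C to rt
Reagents that add atoms: acetic anhydride CC(=O)OC(C)=O
Why: DMAP-catalysed acylation of the primary alcohol (esterification) has no effect on the alkenyl bromide.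

**Main line**

Step 5
Reactants: 10 but-2-yne-1,4-diol
Product: 11 4-[(4-methoxyphenyl)methoxy]but-2-yn-1-ol
Conditions: 10 (3 equiv), NaH (1 equiv), 4-methoxybenzyl chloride (1 equiv), Bu4NI (cat.), DMF, 0 °C to rt
Reagents that add atoms: 4-methoxybenzyl chloride COc1ccc(CCl)cc1
Why: Williamson etherification of the monoalkoxide, in which the excess of diol limits double alkylation and is washed out with water.

Step 6
Reactants: 11 4-[(4-methoxyphenyl)methoxy]but-2-yn-1-ol
Product: 13 (Z)-3-iodo-4-[(4-methoxyphenyl)methoxy]but-2-en-1-ol, via cyclic alkenylalanate 12 (not isolated)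
Conditions: NaAlH2(OCH2CH2OMe)2 (Red-Al, 1.6 equiv), THF, 0 °C; then I2, THF, −78 to 0 °C
Reagents that add atoms: iodine II
Why: Hydroxyl-directed trans-hydroalumination places aluminium on the alkyne carbon remote from the alkoxide in a five-membered alanate (kept at or below 0 °C so that the ether is not expelled), and iodinolysis with retention gives the Z iodide in which iodine, the later C4 attachment, is cis to the C1 hydroxymethyl.

Step 7
Reactants: 13 (Z)-3-iodo-4-[(4-methoxyphenyl)methoxy]but-2-en-1-ol; 14 prop-2-enal
Product: 15 (2Z)-3-{[(4-methoxyphenyl)methoxy]methyl}hexa-2,5-diene-1,4-diol (racemic at C4)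
Conditions: 14 (3 equiv), CrCl2 (5 equiv), NiCl2 (1 mol%), DMSO, rt
Reagents that add atoms: none
Why: Nozaki–Hiyama–Kishi coupling, in which zerovalent nickel inserts into the C–I bond, transmetalation to trivalent chromium keeps the alkene geometry and the alkenylchromium adds 1,2 to acrolein in the presence of the free hydroxyl, gives the C4 carbinol as a racemate, which is acceptable because C4 ends as a ketone.

Step 8
Reactants: 15 (2Z)-3-{[(4-methoxyphenyl)methoxy]methyl}hexa-2,5-diene-1,4-diol
Product: 16 bis(triethylsilyl) ether of 15 (O1 and O4; racemic)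
Conditions: Et3SiCl (2.5 equiv), imidazole (5 equiv), DMAP (cat.), DMF, 0 °C to rt
Reagents that add atoms: chlorotriethylsilane CC[Si](Cl)(CC)CC
Why: Silyl ether formation on both hydroxyls in one operation gives a primary (C1) and a hindered secondary (C4) triethylsilyl ether that can be told apart later.

Step 9
Reactants: 16 bis(triethylsilyl) ether
Product: 17 (2Z)-4-[(triethylsilyl)oxy]-2-{1-[(triethylsilyl)oxy]prop-2-en-1-yl}but-2-en-1-ol (racemic; free C7 hydroxymethyl)
Conditions: DDQ (1.3 equiv), CH2Cl2/pH 7 buffer (10:1), 0 °C
Reagents that add atoms: none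
Why: Oxidative cleavage of the 4-methoxybenzyl ether by DDQ (hydride abstraction from the electron-rich benzylic position, then hydrolysis) frees the C7 hydroxyl while silyl ethers and isolated alkenes are inert under buffered conditions.

Step 10
Reactants: 17 primary allylic alcohol
Product: 18 epoxy alcohol (oxirane on C5–C6 as in the target; both C4 epimers)
Conditions: Ti(OiPr)4 (0.2 equiv), D-(−)-diethyl tartrate (0.25 equiv), t-BuOOH (2 equiv, decane), 4 Å sieves, CH2Cl2, −20 °C
Reagents that add atoms: tert-butyl hydroperoxide CC(C)(C)OO
Why: Sharpless asymmetric epoxidation, in which the titanium tartrate complex bound through the C7 hydroxyl delivers oxygen to one face of the Z-trisubstituted C5=C6 alkene under reagent control, should give with D-(−)-tartrate the oxirane configuration of the target (the face opposite to that taken by L-(+)-tartrate, which gives 2S epoxy alcohols from E-2-alken-1-ols), and syn addition keeps C4 and C1 cis.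

Step 11
Reactants: 18 epoxy alcohol
Product: 19 epoxy aldehyde (C7 formyl on C5; both C4 epimers)
Conditions: Dess–Martin periodinane (1.5 equiv), pyridine, CH2Cl2, 0 °C to rt
Reagents that add atoms: none
Why: Dess–Martin oxidation of the primary epoxy alcohol under pyridine buffering gives the aldehyde without acid or base that could open the oxirane, and C5 is quaternary so nothing can epimerise.

Step 12
Reactants: 19 epoxy aldehyde; 7 2-[(1E,3E)-4-iodo-3-methylbuta-1,3-dien-1-yl]-1,3-dioxolane
Product: 20 C7 carbinol (7S; full chain with C12 as dioxolane; both C4 epimers)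
Conditions: 7 (2.5 equiv), CrCl2 (8 equiv), NiCl2 (1 mol%), DMSO, rt
Reagents that add atoms: none
Why: Nozaki–Hiyama–Kishi coupling forms C7–C8 with retention of the iodide geometry, and in the non-chelated Cornforth-type arrangement of the α-quaternary epoxy aldehyde (C7=O anti to the C5–O oxirane bond) the alkenylchromium should approach past the tied-back oxirane C6–H and away from the branched C4 substituent, which sets the 7S carbinol (the minor 7R epimer is removed by chromatography).

Step 13
Reactants: 20 C7 carbinol
Product: 21 C7 acetate (7S)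
Conditions: Ac2O, pyridine, DMAP (cat.), CH2Cl2, 0 °C to rt
Reagents that add atoms: acetic anhydride CC(=O)OC(C)=O
Why: DMAP-catalysed acetylation of the hindered secondary carbinol takes place at oxygen without touching the C7–O bond, so the 7S configuration is kept.

Step 14
Reactants: 21 C7 acetate
Product: 23 C1 aldehyde (formyl on C6; C4 triethylsilyl ether retained), via alkoxysulfonium chloride 22 (not isolated)
Conditions: (COCl)2 (4 equiv), DMSO (8 equiv), CH2Cl2, −78 to −30 °C; then Et3N, −78 to 0 °C
Reagents that add atoms: none
Why: Swern oxidation applied directly to the silyl ether, in which the activated sulfoxide cleaves the primary triethylsilyl ether to the alkoxysulfonium salt that collapses to the aldehyde on addition of base, leaves the hindered secondary triethylsilyl ether at C4 in place (a known chemoselective oxidative desilylation) and avoids fluoride or base near the acetate.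

Step 15
Reactants: 23 C1 aldehyde; 9 2-bromoprop-2-en-1-yl acetate
Product: 24 C1 carbinol (C2 alkene and CH2OAc in place; C1 and C4 epimers)
Conditions: 9 (4 equiv), CrCl2 (10 equiv), NiCl2 (2 mol%), DMF, rt
Reagents that add atoms: none
Why: Nozaki–Hiyama–Kishi coupling of the alkenyl bromide with the epoxy aldehyde forms C1–C2 and tolerates the acetates, the silyl ether, the dioxolane and the oxirane, and both C1 epimers are used because C1 ends as a ketone.

Step 16
Reactants: 24 C1 carbinol
Product: 25 acyclic cis-epoxy diene diol with free dienal (metathesis substrate; C1 and C4 epimers)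
Conditions: TsOH·H2O (0.3 equiv), THF/H2O (4:1), 0 °C to rt
Reagents that add atoms: water O
Why: Acid-catalysed hydrolysis cleaves the two most labile groups, the secondary triethylsilyl ether and the conjugated dioxolane (stabilised dienyl oxocarbenium ion), while the acetates and the oxirane, which is deactivated by three flanking oxygenated carbons, should survive the dilute non-nucleophilic acid.

Step 17
Reactants: 25 acyclic cis-epoxy diene diol
Product: 26 epoxycyclohexene-1,4-diol (ring closed; C5, C6, C7, chain and acetates as in the target; C1 and C4 epimers)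
Conditions: second-generation Hoveyda–Grubbs catalyst RuCl2(H2IMes)(=CH-C6H4-2-OiPr) (10 mol%, two portions), CH2Cl2 (2 mM), 40 °C
Reagents that add atoms: none
Why: Ring-closing olefin metathesis: the catalyst loads onto the monosubstituted C3 vinyl group, the C3 alkylidene adds [2+2] to the 1,1-disubstituted C2 alkene, and cycloreversion of the ruthenacyclobutane forms C2=C3 and releases Ru=CH2, which gives ethylene on the next turnover. The closest known reaction type is the metathesis closure of 1,7-dienes with one geminally disubstituted terminus to trisubstituted cyclohexenes bearing allylic oxygen. The six-membered carbocycle C1–C6 is closed with the new alkene endocyclic, and the cis-oxirane already holds C4 and C1 on one face so that the two termini can meet. No stereocentre is formed, C5, C6 and C7 are not touched, and every C1/C4 epimer gives a diol that converges in step 18. The step needs selectivity for the C2 terminus over the chain alkenes, because the C3 alkylidene could also close a five-membered ring on C8=C9 or a seven-membered ring on C10=C11; this is secured by the free dienal (both chain alkenes electron-poor, C9 fully substituted, C8 next to the acetoxy-bearing C7) and by the free allylic hydroxyls at C1 and C4, which speed reaction at the two terminal alkenes. High dilution suppresses intermolecular metathesis.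

Step 18
Reactants: 26 epoxycyclohexene-1,4-diol
Product: 27 target ene-dione
Conditions: Dess–Martin periodinane (3 equiv), CH2Cl2, 0 °C to rt
Reagents that add atoms: none
Why: Dess–Martin oxidation of both secondary ring carbinols gives the ene-dione under near-neutral conditions that spare the oxirane, the acetates and the dienal, and all C1/C4 diastereomers converge on the single target.

**Compound list**

1 | prop-2-yn-1-ol (propargyl alcohol) | C#CCO | starting material
2 | alkenylalane: dimethylaluminium (E)-3-(dimethylalumanyl)-2-methylprop-2-en-1-olate | C[Al](C)OC/C(C)=C/[Al](C)C | intermediate (not isolated)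
3 | (E)-3-iodo-2-methylprop-2-en-1-ol | OC/C(C)=C/I | intermediate
4 | (E)-3-iodo-2-methylprop-2-enal | O=C/C(C)=C/I | intermediate
5 | tributyl(1,3-dioxolan-2-ylmethyl)phosphonium bromide | CCCC[P+](CCCC)(CCCC)CC1OCCO1.[Br-] | starting material
6 | phosphonium ylide: tributyl(1,3-dioxolan-2-ylmethylidene)phosphorane | CCCCP(CCCC)(CCCC)=CC1OCCO1 | intermediate (not isolated)
7 | 2-[(1E,3E)-4-iodo-3-methylbuta-1,3-dien-1-yl]-1,3-dioxolane | I/C=C(C)/C=C/C1OCCO1 | intermediate
8 | 2-bromoprop-2-en-1-ol (2-bromoallyl alcohol) | OCC(Br)=C | starting material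
9 | 2-bromoprop-2-en-1-yl acetate | CC(=O)OCC(Br)=C | intermediate
10 | but-2-yne-1,4-diol | OCC#CCO | starting material
11 | 4-[(4-methoxyphenyl)methoxy]but-2-yn-1-ol | COc1ccc(COCC#CCO)cc1 | intermediate
12 | cyclic alkenylalanate, sodium salt (five-membered O–Al–C=C–C ring, two 2-methoxyethoxy ligands on aluminium) | COCCO[Al-]1(OCCOC)OCC=C1COCc1ccc(OC)cc1.[Na+] | intermediate (not isolated)
13 | (Z)-3-iodo-4-[(4-methoxyphenyl)methoxy]but-2-en-1-ol | COc1ccc(COC/C(I)=C/CO)cc1 | intermediate
14 | prop-2-enal (acrolein) | C=CC=O | starting material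
15 | (2Z)-3-{[(4-methoxyphenyl)methoxy]methyl}hexa-2,5-diene-1,4-diol, racemic at C4 (hexadiene C1, C2, C3, C4, C5 are target C1, C6, C5, C4, C3; C4 cis to C1) | COc1ccc(COC/C(=C/CO)C(O)C=C)cc1 | intermediate
16 | (2Z)-3-{[(4-methoxyphenyl)methoxy]methyl}-1,4-bis[(triethylsilyl)oxy]hexa-2,5-diene, racemic | COc1ccc(COC/C(=C/CO[Si](CC)(CC)CC)C(O[Si](CC)(CC)CC)C=C)cc1 | intermediate
17 | (2Z)-4-[(triethylsilyl)oxy]-2-{1-[(triethylsilyl)oxy]prop-2-en-1-yl}but-2-en-1-ol, racemic | OC/C(=C/CO[Si](CC)(CC)CC)C(O[Si](CC)(CC)CC)C=C | intermediate
18 | {(2R,3R)-3-{[(triethylsilyl)oxy]methyl}-2-{1-[(triethylsilyl)oxy]prop-2-en-1-yl}oxiran-2-yl}methanol, both C4 epimers (C4 and C1 cis on the oxirane) | C=CC(O[Si](CC)(CC)CC)[C@]1(CO)O[C@@H]1CO[Si](CC)(CC)CC | intermediate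
19 | (2R,3R)-3-{[(triethylsilyl)oxy]methyl}-2-{1-[(triethylsilyl)oxy]prop-2-en-1-yl}oxirane-2-carbaldehyde, both C4 epimers | C=CC(O[Si](CC)(CC)CC)[C@]1(C=O)O[C@@H]1CO[Si](CC)(CC)CC | intermediate
20 | C7 carbinol: oxirane of 19 carrying on C5 the (1S,2E,4E)-5-(1,3-dioxolan-2-yl)-1-hydroxy-3-methylpenta-2,4-dien-1-yl group (7S), both C4 epimers | C=CC(O[Si](CC)(CC)CC)[C@]1([C@H](/C=C(C)/C=C/C2OCCO2)O)O[C@@H]1CO[Si](CC)(CC)CC | intermediate
21 | C7 acetate of 20 (7S), both C4 epimers | C=CC(O[Si](CC)(CC)CC)[C@]1([C@H](/C=C(C)/C=C/C2OCCO2)OC(C)=O)O[C@@H]1CO[Si](CC)(CC)CC | intermediate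
22 | alkoxysulfonium chloride: 21 with the C1 silyl ether replaced by C1–O–S(+)Me2 Cl(−) | C=CC(O[Si](CC)(CC)CC)[C@]1([C@H](/C=C(C)/C=C/C2OCCO2)OC(C)=O)O[C@@H]1CO[S+](C)C.[Cl-] | intermediate (not isolated)
23 | C1 aldehyde: 21 with the CH2OSiEt3 group on C6 replaced by CHO, both C4 epimers | C=CC(O[Si](CC)(CC)CC)[C@]1([C@H](/C=C(C)/C=C/C2OCCO2)OC(C)=O)O[C@@H]1C=O | intermediate
24 | C1 carbinol: 23 after addition of the 3-acetoxyprop-1-en-2-yl group to C1, C1 and C4 epimers | C=CC(O[Si](CC)(CC)CC)[C@]1([C@H](/C=C(C)/C=C/C2OCCO2)OC(C)=O)O[C@@H]1C(O)C(=C)COC(C)=O | intermediate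
25 | metathesis substrate: acyclic cis-epoxy diene diol, C1–OH and C4–OH free, C7–OAc (7S), CH2OAc on C2, C12 as free (8E,10E)-dienal, C1 and C4 epimers | C=CC(O)[C@]1([C@H](/C=C(C)/C=C/C=O)OC(C)=O)O[C@@H]1C(O)C(=C)COC(C)=O | intermediate
26 | metathesis product: 7-oxabicyclo[4.1.0]hept-3-ene-2,5-diol with the target's side chain and acetates (C1 and C4 carbinols, epimers) | CC(=O)OCC1=CC(O)[C@]2([C@H](/C=C(C)/C=C/C=O)OC(C)=O)O[C@@H]2C1O | intermediate
27 | (1S,2E,4E)-1-[(1R,6S)-4-(acetoxymethyl)-2,5-dioxo-7-oxabicyclo[4.1.0]hept-3-en-1-yl]-3-methyl-6-oxohexa-2,4-dien-1-yl acetate | CC(=O)OCC1=CC(=O)[C@]2([C@H](/C=C(C)/C=C/C=O)OC(C)=O)O[C@@H]2C1=O | target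

**Totals**

Total step count: 18. Longest linear sequence: 14 steps (steps 5 to 18, from but-2-yne-1,4-diol).

**Steps most likely to fail**

Step 17. What may go wrong: the C3 alkylidene closes onto C8=C9 to a spiro five-membered ring, or is consumed by cross-metathesis, faster than it engages the hindered 1,1-disubstituted C2 alkene. The fallback shields C8=C9 sterically and installs the C7 acetate last. It sets out from 20: TBSOTf and 2,6-lutidine in CH2Cl2 at −78 °C give the C7 tert-butyldimethylsilyl ether F1; Swern oxidation as in step 14 passes through the alkoxysulfonium chloride F2 (not isolated) to the C1 aldehyde F3; coupling with 9 under the conditions of step 15 gives the C1 carbinol F4; TsOH·H2O in wet THF removes the triethylsilyl group and the dioxolane but not the hindered silyl ether on C7 and gives the silyl-protected dienal diol F5; metathesis with the catalyst of step 17, now with a bulky silyloxy group beside C8=C9, gives the cyclohexenediol F6; Dess–Martin periodinane gives the silyl-protected ene-dione F7; HF·pyridine in THF/pyridine frees the C7 hydroxyl to give the hydroxy ene-dione F8; Ac2O and pyridine in CH2Cl2 at 0 °C then return to 27.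

Step 12. What may go wrong: poor facial discrimination in the addition of the alkenylchromium to the α-quaternary epoxy aldehyde, or preferential attack on the C4 side, made harder to read by the C4 epimer mixture.

Step 15. What may go wrong: loss of the acetoxy group from the metallated allyl acetate by β-elimination to an allene, so that the alkenylmetal is spent before it adds. The fallback couples the free alcohol and acetylates afterwards. It sets out from 23: coupling with the free alcohol 8 (CrCl2, NiCl2, DMF, rt), whose β-oxygen is a poor leaving group, gives the diol F9; acetyl chloride and 2,4,6-collidine in CH2Cl2 at −78 °C acetylate only the primary allylic hydroxyl, and the branch comes back to the route at 24.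

**Further compounds**

F1 | step 17 | C7 tert-butyldimethylsilyl ether of 20 | C=CC(O[Si](CC)(CC)CC)[C@]1([C@H](/C=C(C)/C=C/C2OCCO2)O[Si](C)(C)C(C)(C)C)O[C@@H]1CO[Si](CC)(CC)CC
F2 | step 17 | alkoxysulfonium chloride from F1 (not isolated) | C=CC(O[Si](CC)(CC)CC)[C@]1([C@H](/C=C(C)/C=C/C2OCCO2)O[Si](C)(C)C(C)(C)C)O[C@@H]1CO[S+](C)C.[Cl-]
F3 | step 17 | C1 aldehyde with C7 silyl ether | C=CC(O[Si](CC)(CC)CC)[C@]1([C@H](/C=C(C)/C=C/C2OCCO2)O[Si](C)(C)C(C)(C)C)O[C@@H]1C=O
F4 | step 17 | C1 carbinol with C7 silyl ether | C=CC(O[Si](CC)(CC)CC)[C@]1([C@H](/C=C(C)/C=C/C2OCCO2)O[Si](C)(C)C(C)(C)C)O[C@@H]1C(O)C(=C)COC(C)=O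
F5 | step 17 | silyl-protected dienal diol | C=CC(O)[C@]1([C@H](/C=C(C)/C=C/C=O)O[Si](C)(C)C(C)(C)C)O[C@@H]1C(O)C(=C)COC(C)=O
F6 | step 17 | cyclohexenediol with C7 silyl ether | CC(=O)OCC1=CC(O)[C@]2([C@H](/C=C(C)/C=C/C=O)O[Si](C)(C)C(C)(C)C)O[C@@H]2C1O
F7 | step 17 | silyl-protected ene-dione | CC(=O)OCC1=CC(=O)[C@]2([C@H](/C=C(C)/C=C/C=O)O[Si](C)(C)C(C)(C)C)O[C@@H]2C1=O
F8 | step 17 | hydroxy ene-dione (C7–OH) | CC(=O)OCC1=CC(=O)[C@]2([C@H](/C=C(C)/C=C/C=O)O)O[C@@H]2C1=O
F9 | step 15 | diol with free hydroxymethyl on C2 | C=CC(O[Si](CC)(CC)CC)[C@]1([C@H](/C=C(C)/C=C/C2OCCO2)OC(C)=O)O[C@@H]1C(O)C(=C)CO
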